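Its constants belong to no real substance; what happens was integrated by code.

I decided to reckon this catalyst by the time one lap of its cycle takes, and I set the flasks down first.

    catalyst intermediate D ⇌ free catalyst + target (K1 = 0.39 M, k1 = 49 min⁻¹)
    starting material + target → side product (k2 = 1.5 M⁻¹ min⁻¹)
    starting material + free catalyst → catalyst intermediate A (k3 = 5300 M⁻¹ min⁻¹)
    catalyst intermediate A → catalyst intermediate B (k4 = 1.3 min⁻¹)
    reagent + catalyst intermediate B → catalyst intermediate C (k5 = 63 M⁻¹ min⁻¹)
    free catalyst + added ligand ⇌ idle complex, settled at all times (K6 = 1100 M⁻¹)
    catalyst intermediate C ⇌ released group + catalyst intermediate D (K7 = 0.60 M, k7 = 1.8 min⁻¹)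

| flask | starting material | reagent | free catalyst | added ligand | remark | time |
|---|---|---|---|---|---|---|
| zeta | 20 mM | 0.950 equiv | 3.4 mol% | 0.37 mM | a single well-mixed tank run continuously and read at steady state, 1.0 h in it on average |  |
| epsilon | 20 mM | 0.950 equiv (fed, over 1.00 h) | 3.4 mol% | 0.37 mM | a stirred flask in which reagent is dosed at a steady rate over 1.00 h without added volume, worked up at 1.0 h | 1.0 h |
| alpha | 20 mM | 0.950 equiv | 3.4 mol% | 0.37 mM | a single well-mixed tank run continuously and read at steady state, 10.0 h in it on average |  |
| eta | 20 mM | 0.950 equiv | 3.4 mol% | 0.37 mM | everything together in a closed stirred flask, run for 1.0 h | 1.0 h |

- percent here means starting material units held: one side product counts as two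
- the stated concentrations are those of everything mixed, before any reaction; amounts are the same in each set-up
- the feed brings no volume worth counting
- run time (epsilon): 1.0 h

- order of the set-ups by the amount of target at the outlet or at the end, in percent of the starting material put in, highest first (zeta / epsilon / alpha / eta)
- amount of target at the outlet or at the end, in percent of the starting material put in, zeta
- amount of target at the outlet or at the end, in percent of the starting material put in, epsilon
- amount of target at the outlet or at the end, in percent of the starting material put in, alpha
- amount of target at the outlet or at the end, in percent of the starting material put in, eta

What stayed nearly constant? The catalyst did: its 0.680 mM, counted over its forms, is far less than the starting material, so it had to go round many times, and I took the target to appear at the pace of those laps.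

What did a lap cost? The change of catalyst intermediate A into B and the forward break-up of C together cost 1.32 min, whatever the concentrations. Capture of starting material and release of target cost 0.0298 min at the charge, much less, so I dropped them for as long as starting material stood near its charge. The wait for reagent grows as reagent falls. I therefore named the half-speed reagent level, the reagent concentration at which its wait equals the fixed waits, 12.0 mM, a Michaelis-type constant. The laps then run at a top speed of 0.513 mM min⁻¹ times reagent over reagent plus that level. The charge of 19.0 mM stands less than twice that level, so the catalyst slows as reagent falls.

What did each vessel allow? Balancing feed against laps, the zeta tank holds reagent at 7.32 mM. Its side product, from the same balance, is 3.52 mM, which leaves 40.8% target, with catalyst-held material uncounted. The alpha tank holds 0.755 mM and 1.64 mM of side product, which leaves 83.0% target. That same balance leaves the alpha tank with 0.110 mM of starting material, at which capture alone waits 1.71 min, more than the fixed waits, so the lap I used for the alpha tank was too short and its figure is a rough one. The eta flask starts at more reagent than the zeta tank ever sees, so I placed it above zeta. The epsilon flask starts from none, so I placed it last.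

The forecast gave alpha > eta > zeta > epsilon, with 41.5%, 32%, 85% and 49% for zeta, epsilon, alpha and eta, holding that “dosing starves the reagent step further”.

The simulation gave alpha > eta > zeta > epsilon, with 40.3%, 32.1%, 84.2% and 50.9% in the same sequence.

The zeta tank held reagent at 7.50 mM where I had 7.32 mM. The epsilon flask had not come to rest at 1.0 h: left ten times as long, to 10.0 h, it gives 58.5% target, 26 percentage points more. Its reagent peaked at 9.60 mM, where the half-speed level gives 0.228 mM min⁻¹. At that speed held, the 7.19 mM of starting material left at its end lasts 31.5 min, less than the 9.00 h that follow.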